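**Plan**

- Retrosynthesis: both bonds to the ketone carbon are cut first (ring A C1'–C(O) and C(O)–CH2). That carbon lies between the 2,4-dioxygenated ring A and the CH2CH2 tether to C6 of the chromene, so it can be supplied as carbon monoxide between a ring A iodide and a primary 2-(chromen-6-yl)ethylborane.
- The borane goes back to the 6-vinylchromene and, by methylenation, to the 6-carbaldehyde. The C7–prenyl bond is cut by a Claisen shift from O8, and the pyran ring (C4–C4a bond) by a propargyl ether rearrangement on 3,4-dihydroxybenzaldehyde.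
- Forward: the pyran ring is built first (the only ring formed), then the prenyl group at C7, then the vinyl group. Hydroboration and the three-component coupling join the two aromatic halves, and desilylation ends the route.
- Stereochemistry: the target has no stereocentre. The chromene C3=C4 alkene is cis by ring constraint and the prenyl alkene has no geometry to set.
- The phenols are carried as tert-butyldimethylsilyl ethers so that the last step uses fluoride and not acid, which could cyclise the ortho-prenylphenol or hydrate the chromene.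

Key step: step 10

Remark on the chemistry: 9-BBN is taken as its commercial THF solution, and the borane of step 9 is carried into step 10 in the same flask.

**Step 1**
Reactants: 1 3,4-dihydroxybenzaldehyde; 2 3-chloro-3-methylbut-1-yne
Product: 3 3-hydroxy-4-[(2-methylbut-3-yn-2-yl)oxy]benzaldehyde
Conditions: K2CO3 (1.1 equiv), KI, CuI (cat.), DMF, 50 °C
Reagents that add atoms: none
Why: Copper-assisted Williamson-type O-propargylation: the 4-OH para to the formyl group is the more acidic phenol, so with about one equivalent of carbonate its phenoxide is formed and alkylated preferentially by the tertiary propargylic chloride.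

**Step 2**
Reactants: 3 3-hydroxy-4-[(2-methylbut-3-yn-2-yl)oxy]benzaldehyde
Product: 5 8-hydroxy-2,2-dimethyl-2H-chromene-6-carbaldehyde, via allenylphenol 4 (not isolated)
Conditions: N,N-diethylaniline, 185 °C
Reagents that add atoms: none
Why: Aromatic propargyl Claisen rearrangement into C5 of the benzaldehyde, the only free position ortho to the ether oxygen, gives allenylphenol 4, and its 1,5-hydrogen shift followed by oxa-6π electrocyclisation closes the 2,2-dimethylpyran ring (the classical thermal chromene synthesis).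

**Step 3**
Reactants: 5 8-hydroxy-2,2-dimethyl-2H-chromene-6-carbaldehyde; 2 3-chloro-3-methylbut-1-yne
Product: 6 2,2-dimethyl-8-[(2-methylbut-3-yn-2-yl)oxy]-2H-chromene-6-carbaldehyde
Conditions: K2CO3, KI, CuI (cat.), acetone, reflux
Reagents that add atoms: none
Why: The same copper-assisted O-propargylation, now on the single remaining phenol at C8, at a temperature too low for the new ether to rearrange.

**Step 4**
Reactants: 6 2,2-dimethyl-8-[(2-methylbut-3-yn-2-yl)oxy]-2H-chromene-6-carbaldehyde
Product: 7 2,2-dimethyl-8-[(2-methylbut-3-en-2-yl)oxy]-2H-chromene-6-carbaldehyde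
Conditions: H2 (1 atm), Pd/CaCO3 poisoned with Pb(OAc)2 (Lindlar catalyst), quinoline, EtOAc, rt
Reagents that add atoms: none
Why: Lindlar semi-hydrogenation of a terminal alkyne stops at the alkene, and the poisoned catalyst should leave the cyclic styrenyl alkene of the chromene and the aldehyde untouched.

**Step 5**
Reactants: 7 2,2-dimethyl-8-[(2-methylbut-3-en-2-yl)oxy]-2H-chromene-6-carbaldehyde
Product: 9 8-hydroxy-2,2-dimethyl-7-(3-methylbut-2-en-1-yl)-2H-chromene-6-carbaldehyde, via cyclohexadienone 8 (not isolated)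
Conditions: o-xylene, 130 °C
Reagents that add atoms: none
Why: Aromatic Claisen rearrangement: the 1,1-dimethylallyl group is delivered with allylic inversion to C7, the only hydrogen-bearing carbon ortho to O8, so that the linear prenyl group results and cyclohexadienone 8 re-aromatises by enolisation.

**Step 6**
Reactants: 9 8-hydroxy-2,2-dimethyl-7-(3-methylbut-2-en-1-yl)-2H-chromene-6-carbaldehyde
Product: 10 8-[(tert-butyldimethylsilyl)oxy]-2,2-dimethyl-7-(3-methylbut-2-en-1-yl)-2H-chromene-6-carbaldehyde
Conditions: TBSCl, imidazole, DMF, rt → 40 °C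
Reagents that add atoms: tert-butyldimethylsilyl chloride, CC(C)(C)[Si](C)(C)Cl
Why: Standard imidazole-promoted silylation of a phenol, which masks the acidic OH for the ylide and borane steps and can later be removed by fluoride without acid.

**Step 7**
Reactants: 10 8-[(tert-butyldimethylsilyl)oxy]-2,2-dimethyl-7-(3-methylbut-2-en-1-yl)-2H-chromene-6-carbaldehyde
Product: 11 tert-butyl{[6-ethenyl-2,2-dimethyl-7-(3-methylbut-2-en-1-yl)-2H-chromen-8-yl]oxy}dimethylsilane
Conditions: Ph3PCH3Br, NaN(SiMe3)2, THF, 0 °C → rt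
Reagents that add atoms: methyltriphenylphosphonium bromide, C[P+](c1ccccc1)(c1ccccc1)c1ccccc1.[Br-]
Why: Wittig methylenation of an aromatic aldehyde with the non-stabilised ylide, run with a slight deficit of base relative to the phosphonium salt so that the aryl silyl ether is not attacked.

**Step 8**
Reactants: 12 4-iodoresorcinol (4-iodobenzene-1,3-diol)
Product: 13 1-iodo-2,4-bis[(tert-butyldimethylsilyl)oxy]benzene
Conditions: TBSCl, imidazole, DMF, rt
Reagents that add atoms: tert-butyldimethylsilyl chloride, CC(C)(C)[Si](C)(C)Cl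
Why: Routine bis-silylation of both phenols, which leaves the C–I bond untouched and gives a non-acidic, electron-rich coupling partner.

**Step 9**
Reactants: 11 tert-butyl{[6-ethenyl-2,2-dimethyl-7-(3-methylbut-2-en-1-yl)-2H-chromen-8-yl]oxy}dimethylsilane; 14 9-borabicyclo[3.3.1]nonane (9-BBN)
Product: 15 9-{2-[8-[(tert-butyldimethylsilyl)oxy]-2,2-dimethyl-7-(3-methylbut-2-en-1-yl)-2H-chromen-6-yl]ethyl}-9-borabicyclo[3.3.1]nonane
Conditions: 9-BBN (0.5 M in THF, 1.1 equiv), THF, 0 °C → rt; solution carried directly into step 10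
Reagents that add atoms: none
Why: Anti-Markovnikov hydroboration: 9-BBN places boron on the terminal carbon of the monosubstituted styrenyl alkene far faster than it reacts with the trisubstituted prenyl alkene or the hindered cyclic chromene alkene.

**Step 10**
Reactants: 13 1-iodo-2,4-bis[(tert-butyldimethylsilyl)oxy]benzene; 15 9-{2-[8-[(tert-butyldimethylsilyl)oxy]-2,2-dimethyl-7-(3-methylbut-2-en-1-yl)-2H-chromen-6-yl]ethyl}-9-borabicyclo[3.3.1]nonane; 16 carbon monoxide
Product: 17 1-{2,4-bis[(tert-butyldimethylsilyl)oxy]phenyl}-3-[8-[(tert-butyldimethylsilyl)oxy]-2,2-dimethyl-7-(3-methylbut-2-en-1-yl)-2H-chromen-6-yl]propan-1-one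
Conditions: Pd(PPh3)4 (5 mol%), anhydrous K3PO4 (3 equiv), CO (1 atm), THF/toluene, rt → 45 °C
Reagents that add atoms: none
Why: Oxidative addition of iodide 13 to zerovalent palladium gives an arylpalladium iodide (divalent palladium), CO coordinates and the aryl group migrates to it to form an aroylpalladium species, phosphate-activated borane 15 transfers its primary alkyl group, and reductive elimination releases ketone 17 with both bonds to the carbonyl carbon newly made. The closest known reaction is the carbonylative Suzuki–Miyaura coupling of B-alkyl-9-BBN reagents with iodoarenes to give aryl alkyl ketones. No ring is closed and no stereocentre is formed. The selectivity needed is carbonylative over direct aryl–alkyl coupling; it is secured by the two donor oxygens ortho and para to the palladium-bearing carbon, which speed aryl migration to CO, by the slow transmetalation of an alkylborane with anhydrous K3PO4 at low temperature, and by keeping the solution saturated with CO. Only the primary B–CH2 bond transfers, the two secondary bicyclic B–C bonds being inert, and the trisubstituted prenyl alkene and the hindered chromene alkene should not insert into the acylpalladium intermediate.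

**Step 11**
Reactants: 17 1-{2,4-bis[(tert-butyldimethylsilyl)oxy]phenyl}-3-[8-[(tert-butyldimethylsilyl)oxy]-2,2-dimethyl-7-(3-methylbut-2-en-1-yl)-2H-chromen-6-yl]propan-1-one
Product: 18 1-(2,4-dihydroxyphenyl)-3-[8-hydroxy-2,2-dimethyl-7-(3-methylbut-2-en-1-yl)-2H-chromen-6-yl]propan-1-one (CNP0290651.0)
Conditions: Bu4NF, AcOH, THF, 0 °C
Reagents that add atoms: none
Why: Fluoride-mediated cleavage of the three aryl silyl ethers, driven by Si–F bond formation and buffered with acetic acid, should free the phenols without any acid strong enough to cyclise the ortho-prenylphenol or hydrate the chromene.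

**Compound list**

1 | 3,4-dihydroxybenzaldehyde | O=Cc1ccc(O)c(O)c1 | starting material
2 | 3-chloro-3-methylbut-1-yne | CC(C)(Cl)C#C | starting material
3 | 3-hydroxy-4-[(2-methylbut-3-yn-2-yl)oxy]benzaldehyde | CC(C)(C#C)Oc1ccc(C=O)cc1O | intermediate
4 | 3,4-dihydroxy-5-(3-methylbuta-1,2-dien-1-yl)benzaldehyde (allenylphenol) | CC(C)=C=Cc1cc(C=O)cc(O)c1O | intermediate (not isolated)
5 | 8-hydroxy-2,2-dimethyl-2H-chromene-6-carbaldehyde | CC1(C)C=Cc2cc(C=O)cc(O)c2O1 | intermediate
6 | 2,2-dimethyl-8-[(2-methylbut-3-yn-2-yl)oxy]-2H-chromene-6-carbaldehyde | CC1(C)C=Cc2cc(C=O)cc(OC(C)(C)C#C)c2O1 | intermediate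
7 | 2,2-dimethyl-8-[(2-methylbut-3-en-2-yl)oxy]-2H-chromene-6-carbaldehyde | CC1(C)C=Cc2cc(C=O)cc(OC(C)(C)C=C)c2O1 | intermediate
8 | 2,2-dimethyl-7-(3-methylbut-2-en-1-yl)-8-oxo-7,8-dihydro-2H-chromene-6-carbaldehyde (racemic cyclohexadienone) | O=C1C(CC=C(C)C)C(C=O)=CC2=C1OC(C)(C)C=C2 | intermediate (not isolated)
9 | 8-hydroxy-2,2-dimethyl-7-(3-methylbut-2-en-1-yl)-2H-chromene-6-carbaldehyde | CC(C)=CCc1c(C=O)cc2c(c1O)OC(C)(C)C=C2 | intermediate
10 | 8-[(tert-butyldimethylsilyl)oxy]-2,2-dimethyl-7-(3-methylbut-2-en-1-yl)-2H-chromene-6-carbaldehyde | CC(C)=CCc1c(C=O)cc2c(c1O[Si](C)(C)C(C)(C)C)OC(C)(C)C=C2 | intermediate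
11 | tert-butyl{[6-ethenyl-2,2-dimethyl-7-(3-methylbut-2-en-1-yl)-2H-chromen-8-yl]oxy}dimethylsilane | CC(C)=CCc1c(C=C)cc2c(c1O[Si](C)(C)C(C)(C)C)OC(C)(C)C=C2 | intermediate
12 | 4-iodoresorcinol | Oc1ccc(I)c(O)c1 | starting material
13 | 1-iodo-2,4-bis[(tert-butyldimethylsilyl)oxy]benzene | CC(C)(C)[Si](C)(C)Oc1ccc(I)c(O[Si](C)(C)C(C)(C)C)c1 | intermediate
14 | 9-borabicyclo[3.3.1]nonane | B1C2CCCC1CCC2 | starting material
15 | 9-{2-[8-[(tert-butyldimethylsilyl)oxy]-2,2-dimethyl-7-(3-methylbut-2-en-1-yl)-2H-chromen-6-yl]ethyl}-9-borabicyclo[3.3.1]nonane | CC(C)=CCc1c(CCB2C3CCCC2CCC3)cc2c(c1O[Si](C)(C)C(C)(C)C)OC(C)(C)C=C2 | intermediate (used in solution)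
16 | carbon monoxide | [C-]#[O+] | starting material
17 | 1-{2,4-bis[(tert-butyldimethylsilyl)oxy]phenyl}-3-[8-[(tert-butyldimethylsilyl)oxy]-2,2-dimethyl-7-(3-methylbut-2-en-1-yl)-2H-chromen-6-yl]propan-1-one | CC(C)=CCc1c(CCC(=O)c2ccc(O[Si](C)(C)C(C)(C)C)cc2O[Si](C)(C)C(C)(C)C)cc2c(c1O[Si](C)(C)C(C)(C)C)OC(C)(C)C=C2 | intermediate
18 | 1-(2,4-dihydroxyphenyl)-3-[8-hydroxy-2,2-dimethyl-7-(3-methylbut-2-en-1-yl)-2H-chromen-6-yl]propan-1-one | CC(C)=CCc1c(CCC(=O)c2ccc(O)cc2O)cc2c(c1O)OC(C)(C)C=C2 | target

**Step count**

Total: 11 steps. Longest linear sequence: 10 steps (steps 1–7, 9, 10, 11); step 8 is the one-step side branch to the ring A iodide.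

**Steps most likely to fail**

Step 10. The alkyl group may be transferred to the arylpalladium species before CO has inserted, giving direct aryl–alkyl coupling. Transmetalation at the crowded ortho-silyloxy aroylpalladium centre may also be slow enough that the borane is lost by protodeboronation. The fallback sets out from aldehyde 10 and returns at ketone 17, building the three-carbon bridge by aldol chemistry. Commercial 2,4-dihydroxyacetophenone is bis-silylated (TBSCl, imidazole, DMF) to 1-{2,4-bis[(tert-butyldimethylsilyl)oxy]phenyl}ethan-1-one F1. Its lithium enolate (LiN(SiMe3)2, THF, −78 °C) should add to aldehyde 10 to give the racemic β-hydroxy ketone 1-{2,4-bis[(tert-butyldimethylsilyl)oxy]phenyl}-3-[8-[(tert-butyldimethylsilyl)oxy]-2,2-dimethyl-7-(3-methylbut-2-en-1-yl)-2H-chromen-6-yl]-3-hydroxypropan-1-one F2. Mesylation and elimination (MsCl, Et3N, then DBU) should give the (E)-chalcone (E)-1-{2,4-bis[(tert-butyldimethylsilyl)oxy]phenyl}-3-[8-[(tert-butyldimethylsilyl)oxy]-2,2-dimethyl-7-(3-methylbut-2-en-1-yl)-2H-chromen-6-yl]prop-2-en-1-one F3. Conjugate reduction of the enone with [(Ph3P)CuH]6 (Stryker's reagent), which leaves the prenyl and chromene alkenes alone, then gives 17.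

Step 5. The tertiary allyl ether may fragment on heating to phenol 5 and isoprene, or the allyl group may travel on to the para position C5 in competition with the ortho shift. The fallback sets out from phenol 5 and returns at 9, moving the unit as a primary allyl group that cannot fragment. O-Allylation (allyl bromide, K2CO3, acetone) gives 2,2-dimethyl-8-(prop-2-en-1-yloxy)-2H-chromene-6-carbaldehyde F4. Aromatic Claisen rearrangement (N,N-diethylaniline, 190 °C) places the allyl group at C7 to give 8-hydroxy-2,2-dimethyl-7-(prop-2-en-1-yl)-2H-chromene-6-carbaldehyde F5. Olefin cross-metathesis with excess 2-methylbut-2-ene and the second-generation Grubbs catalyst (1,3-dimesitylimidazolidin-2-ylidene)(PCy3)Cl2Ru=CHPh then converts the allyl into the prenyl group and gives 9; the hindered cyclic chromene alkene should not take part.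

Step 1. The slow tertiary electrophile may fail to discriminate between the two phenoxides, or alkylation may run on to the bis-ether. The fallback sets out from chloride 2, uses commercial vanillin (4-hydroxy-3-methoxybenzaldehyde) in place of 1, and returns at 5. The single free phenol of vanillin is propargylated under the conditions of step 1 to give 3-methoxy-4-[(2-methylbut-3-yn-2-yl)oxy]benzaldehyde F6. Thermal rearrangement as in step 2 gives 8-methoxy-2,2-dimethyl-2H-chromene-6-carbaldehyde F7. Nucleophilic O-demethylation with NaSEt in DMF at 120 °C (SN2 attack at the methyl group, leaving the tertiary chromene ether and the alkene untouched) then gives 5.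

**Further compounds**

F1 | step 10 | 1-{2,4-bis[(tert-butyldimethylsilyl)oxy]phenyl}ethan-1-one | CC(=O)c1ccc(O[Si](C)(C)C(C)(C)C)cc1O[Si](C)(C)C(C)(C)C
F2 | step 10 | 1-{2,4-bis[(tert-butyldimethylsilyl)oxy]phenyl}-3-[8-[(tert-butyldimethylsilyl)oxy]-2,2-dimethyl-7-(3-methylbut-2-en-1-yl)-2H-chromen-6-yl]-3-hydroxypropan-1-one (racemic) | CC(C)=CCc1c(C(O)CC(=O)c2ccc(O[Si](C)(C)C(C)(C)C)cc2O[Si](C)(C)C(C)(C)C)cc2c(c1O[Si](C)(C)C(C)(C)C)OC(C)(C)C=C2
F3 | step 10 | (E)-1-{2,4-bis[(tert-butyldimethylsilyl)oxy]phenyl}-3-[8-[(tert-butyldimethylsilyl)oxy]-2,2-dimethyl-7-(3-methylbut-2-en-1-yl)-2H-chromen-6-yl]prop-2-en-1-one | CC(C)=CCc1c(/C=C/C(=O)c2ccc(O[Si](C)(C)C(C)(C)C)cc2O[Si](C)(C)C(C)(C)C)cc2c(c1O[Si](C)(C)C(C)(C)C)OC(C)(C)C=C2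
F4 | step 5 | 2,2-dimethyl-8-(prop-2-en-1-yloxy)-2H-chromene-6-carbaldehyde | CC1(C)C=Cc2cc(C=O)cc(OCC=C)c2O1
F5 | step 5 | 8-hydroxy-2,2-dimethyl-7-(prop-2-en-1-yl)-2H-chromene-6-carbaldehyde | C=CCc1c(C=O)cc2c(c1O)OC(C)(C)C=C2
F6 | step 1 | 3-methoxy-4-[(2-methylbut-3-yn-2-yl)oxy]benzaldehyde | COc1cc(C=O)ccc1OC(C)(C)C#C
F7 | step 1 | 8-methoxy-2,2-dimethyl-2H-chromene-6-carbaldehyde | COc1cc(C=O)cc2c1OC(C)(C)C=C2
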